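The route cuts ring C at its carbonyl carbon. C4 is a one-carbon bridge between C4a of ring A and the OMe-substituted C3, so it is brought in as carbon monoxide. One palladium-catalysed operation joins an aryl iodide, CO and the enolate of an α-methoxy aryl ketone (C2, C3, 3-OMe, ring B). Acid then closes O1–C2. The iodide is a phloroglucinol ring that already carries the (R)-1-arylethyl group. Before iodination this ring is symmetric about the future C8–C5 axis, so its two open positions are equivalent and one mono-iodide results. A benzyl ether on future O5 and acid-labile MOM ethers on future O1 and O7 leave O1 as the only oxygen able to cyclise.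

Key step: step 6

Assumption: the sense of induction of the phosphoric acid on a styrene flanked by two ortho hydroxyls cannot be predicted with confidence, so (R)-TRIP is written and its enantiomer is used if a trial run delivers the S product.

Step 1
Reactants: 1 2,4,6-trihydroxyacetophenone
Product: 2 1-[4-(benzyloxy)-2,6-dihydroxyphenyl]ethanone
Conditions: BnBr (1.0 equiv), K2CO3 (1.05 equiv), DMF, 0 °C → rt
Reagents that add atoms: benzyl bromide, BrCc1ccccc1
Why: Williamson ether synthesis: the 2- and 6-hydroxyls are held in hydrogen bonds to the acetyl oxygen and are less acidic, so one equivalent of base and halide should alkylate the free 4-OH first.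

Step 2
Reactants: 2 1-[4-(benzyloxy)-2,6-dihydroxyphenyl]ethanone; 3 1-(benzyloxy)-4-bromobenzene
Product: 6 5-(benzyloxy)-2-[1-(4-benzyloxyphenyl)ethenyl]benzene-1,3-diol, via arylmagnesium bromide 4 (not isolated), via tertiary alcohol 5 (not isolated)
Conditions: 3 (4 equiv), Mg turnings, THF, reflux; 2 in THF, 0 → 60 °C; cold 1 M HCl; crude 5, p-TsOH·H2O (2 mol %), CH2Cl2, rt
Reagents that add atoms: none
Why: Grignard addition followed by E1 dehydration, the usual entry to 2-(1-arylvinyl)phenols: two equivalents of 4 deprotonate the phenols, a third adds to the magnesium-chelated carbonyl, and the doubly benzylic, electron-rich alcohol 5 ionises and loses water under a trace of acid, so no stereocentre is carried forward.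

Step 3
Reactants: 6 5-(benzyloxy)-2-[1-(4-benzyloxyphenyl)ethenyl]benzene-1,3-diol
Product: 8 5-(benzyloxy)-2-[(1R)-1-(4-benzyloxyphenyl)ethyl]benzene-1,3-diol, via o-quinone methide 7 (not isolated)
Conditions: (R)-TRIP (5 mol %), diethyl Hantzsch ester (1.3 equiv), CH2Cl2, rt, N2
Reagents that add atoms: none
Why: Chiral-phosphoric-acid-catalysed asymmetric transfer hydrogenation of a 2-(1-arylvinyl)phenol: the acid protonates the CH2 terminus to give o-quinone methide 7, the phosphate binds both 7 (through O–H) and the dihydropyridine (through N–H), and hydride passes to one face of the exocyclic carbon, so the R centre is set under catalyst control.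

Step 4
Reactants: 8 5-(benzyloxy)-2-[(1R)-1-(4-benzyloxyphenyl)ethyl]benzene-1,3-diol
Product: 9 5-(benzyloxy)-2-[(1R)-1-(4-benzyloxyphenyl)ethyl]-1,3-bis(methoxymethoxy)benzene
Conditions: MOMCl (3 equiv), iPr2NEt (4 equiv), CH2Cl2, 0 °C → rt
Reagents that add atoms: chloromethyl methyl ether, COCCl
Why: O-alkylation of phenols with an α-chloro ether (MOM protection): capping both phenols alike keeps the ring symmetric for step 5, leaves no acidic O–H or phenoxide to consume enolate or trap the aroylpalladium species in step 6, and uses a small acetal that fits beside the sec-alkyl group and is removed by the acid that closes ring C.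

Step 5
Reactants: 9 5-(benzyloxy)-2-[(1R)-1-(4-benzyloxyphenyl)ethyl]-1,3-bis(methoxymethoxy)benzene
Product: 10 1-(benzyloxy)-4-[(1R)-1-(4-benzyloxyphenyl)ethyl]-2-iodo-3,5-bis(methoxymethoxy)benzene
Conditions: NIS (1.0 equiv), MeCN, 0 °C → rt, dark
Reagents that add atoms: N-iodosuccinimide, O=C1CCC(=O)N1I
Why: Electrophilic aromatic iodination of a phloroglucinol triether: the two open positions are interchanged by rotation about the aryl–CH bond so only one mono-iodide can form, the mono-alkoxy and plain phenyl rings are far less nucleophilic, and acid-free conditions spare the acetals and the stereocentre.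

Step 6
Reactants: 10 1-(benzyloxy)-4-[(1R)-1-(4-benzyloxyphenyl)ethyl]-2-iodo-3,5-bis(methoxymethoxy)benzene; 11 2-methoxy-1-(4-methoxyphenyl)ethanone; 12 carbon monoxide
Product: 16 5-(benzyloxy)-8-[(1R)-1-(4-benzyloxyphenyl)ethyl]-7-hydroxy-3-methoxy-2-(4-methoxyphenyl)-4H-chromen-4-one, via sodium enolate 13 (not isolated), via bis-MOM diketone 14 (not isolated), via dihydroxy diketone 15 (not isolated)
Conditions: 11 (2.5 equiv), NaN(SiMe3)2 (2.4 equiv), THF, 0 °C; 10, Pd(dba)2 (5 mol %), Xantphos (6 mol %), 12 (1 atm), THF–dioxane, 80 °C; 1 M HCl quench, extraction; crude 14, HCl (3 M in MeOH), 55 °C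
Reagents that add atoms: none
Why: Oxidative addition of the C–I bond of 10 to zerovalent palladium and migratory insertion of 12 give an aroylpalladium iodide (C4a–C4); enolate 13 replaces iodide and reductive elimination forms C4–C3, and diketone 14 is at once stored as its sodium diketonate by a second equivalent of 13. This is the known palladium-catalysed carbonylative α-arylation of aryl alkyl ketones with aryl iodides, coupled to the acid cyclodehydration of o-hydroxyaryl 1,3-diketones that ends a Baker–Venkataraman flavone synthesis, applied here to a new pair of partners. Methanolic HCl cleaves both MOM acetals (15), the hydroxyl ortho to the new ketone attacks the anisoyl carbonyl in a 6-exo-trig closure (O1–C2), and loss of water makes ring C aromatic. No stereocentre is created, since the methoxy-bearing carbon of 14 and 15 ends as sp2 C3, and the R centre carries neither an acidic hydrogen nor a leaving group, so neither the enolate medium nor dilute acid should touch it. The step needs C- over O-acylation and no ester or amide formation: the wide-bite-angle bisphosphine favours reductive elimination at carbon, any enol ester is an acyl donor that funnels to the more stable diketonate, the MOM caps remove every phenoxide, and keeping 11 in slight excess over NaN(SiMe3)2 leaves no free amide. Ring fusion is decided by the substrate, because iodine sits between O1 and O5 and O5 stays benzylated through the acid stage, so only O1 can close and the arylethyl-bearing carbon must become C8.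

Step 7
Reactants: 16 5-(benzyloxy)-8-[(1R)-1-(4-benzyloxyphenyl)ethyl]-7-hydroxy-3-methoxy-2-(4-methoxyphenyl)-4H-chromen-4-one
Product: 17 5,7-dihydroxy-8-[(1R)-1-(4-hydroxyphenyl)ethyl]-3-methoxy-2-(4-methoxyphenyl)-4H-chromen-4-one
Conditions: H2 (1 atm), Pd/C (10 wt %), EtOAc–MeOH, rt
Reagents that add atoms: none
Why: Catalytic hydrogenolysis of benzyl aryl ethers: the tetrasubstituted C2=C3 bond, the methyl ethers and the all-carbon benzylic stereocentre are inert at one atmosphere, and the neutral medium gives the freed 5-OH no chance of the acid-driven Wessely–Moser ring opening and reclosure that would move the side chain to C6.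

Compound list
1 | 2,4,6-trihydroxyacetophenone | CC(=O)c1c(O)cc(O)cc1O | starting material
2 | 1-[4-(benzyloxy)-2,6-dihydroxyphenyl]ethanone | CC(=O)c1c(O)cc(OCc2ccccc2)cc1O | intermediate
3 | 1-(benzyloxy)-4-bromobenzene | Brc1ccc(OCc2ccccc2)cc1 | starting material
4 | [4-(benzyloxy)phenyl]magnesium bromide | Br[Mg]c1ccc(OCc2ccccc2)cc1 | intermediate
5 | 5-(benzyloxy)-2-[1-(4-benzyloxyphenyl)-1-hydroxyethyl]benzene-1,3-diol (racemic) | CC(O)(c1ccc(OCc2ccccc2)cc1)c1c(O)cc(OCc2ccccc2)cc1O | intermediate
6 | 5-(benzyloxy)-2-[1-(4-benzyloxyphenyl)ethenyl]benzene-1,3-diol | C=C(c1ccc(OCc2ccccc2)cc1)c1c(O)cc(OCc2ccccc2)cc1O | intermediate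
7 | 3-(benzyloxy)-6-[1-(4-benzyloxyphenyl)ethylidene]-5-hydroxycyclohexa-2,4-dien-1-one (o-quinone methide, alkene geometry mobile) | CC(=C1C(=O)C=C(OCc2ccccc2)C=C1O)c1ccc(OCc2ccccc2)cc1 | intermediate
8 | 5-(benzyloxy)-2-[(1R)-1-(4-benzyloxyphenyl)ethyl]benzene-1,3-diol | Oc1cc(OCc2ccccc2)cc(O)c1[C@H](C)c1ccc(OCc2ccccc2)cc1 | intermediate
9 | 5-(benzyloxy)-2-[(1R)-1-(4-benzyloxyphenyl)ethyl]-1,3-bis(methoxymethoxy)benzene | COCOc1cc(OCc2ccccc2)cc(OCOC)c1[C@H](C)c1ccc(OCc2ccccc2)cc1 | intermediate
10 | 1-(benzyloxy)-4-[(1R)-1-(4-benzyloxyphenyl)ethyl]-2-iodo-3,5-bis(methoxymethoxy)benzene (bis-MOM ether of 5-(benzyloxy)-2-[(1R)-1-(4-benzyloxyphenyl)ethyl]-4-iodobenzene-1,3-diol) | COCOc1c(I)c(OCc2ccccc2)cc(OCOC)c1[C@H](C)c1ccc(OCc2ccccc2)cc1 | intermediate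
11 | 2-methoxy-1-(4-methoxyphenyl)ethanone | COCC(=O)c1ccc(OC)cc1 | starting material
12 | carbon monoxide | [C-]#[O+] | starting material
13 | sodium 2-methoxy-1-(4-methoxyphenyl)ethenolate | [Na+].COC=C([O-])c1ccc(OC)cc1 | intermediate
14 | 1-{6-(benzyloxy)-3-[(1R)-1-(4-benzyloxyphenyl)ethyl]-2,4-bis(methoxymethoxy)phenyl}-2-methoxy-3-(4-methoxyphenyl)propane-1,3-dione (epimers at C2 of the propanedione, keto–enol mobile) | COCOc1c(C(=O)C(OC)C(=O)c2ccc(OC)cc2)c(OCc2ccccc2)cc(OCOC)c1[C@H](C)c1ccc(OCc2ccccc2)cc1 | intermediate
15 | 1-{6-(benzyloxy)-3-[(1R)-1-(4-benzyloxyphenyl)ethyl]-2,4-dihydroxyphenyl}-2-methoxy-3-(4-methoxyphenyl)propane-1,3-dione (epimers at C2 of the propanedione) | Oc1c(C(=O)C(OC)C(=O)c2ccc(OC)cc2)c(OCc2ccccc2)cc(O)c1[C@H](C)c1ccc(OCc2ccccc2)cc1 | intermediate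
16 | 5-(benzyloxy)-8-[(1R)-1-(4-benzyloxyphenyl)ethyl]-7-hydroxy-3-methoxy-2-(4-methoxyphenyl)-4H-chromen-4-one | COc1ccc(-c2oc3c([C@H](C)c4ccc(OCc5ccccc5)cc4)c(O)cc(OCc4ccccc4)c3c(=O)c2OC)cc1 | intermediate
17 | 5,7-dihydroxy-8-[(1R)-1-(4-hydroxyphenyl)ethyl]-3-methoxy-2-(4-methoxyphenyl)-4H-chromen-4-one | COc1ccc(-c2oc3c([C@H](C)c4ccc(O)cc4)c(O)cc(O)c3c(=O)c2OC)cc1 | target

Total step count: 7
Longest linear sequence: 7 steps (1 → 2 → 6 → 8 → 9 → 10 → 16 → 17)

Steps most likely to fail

Step 6. The iodide is electron-rich and flanked by two alkoxy groups, so oxidative addition may be slow and the crowded aroylpalladium species may be captured slowly. Three side processes could then take over: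
- reduction of the C–I bond
- O-acylation of the enolate
- palladium insertion into a C–H bond of the neighbouring benzyl ether

The fallback builds the same diketone stepwise with main-group organometallics and sets out from 10. Iodine–magnesium exchange with iPrMgCl·LiCl in THF at −20 to 0 °C gives {6-(benzyloxy)-3-[(1R)-1-(4-benzyloxyphenyl)ethyl]-2,4-bis(methoxymethoxy)phenyl}magnesium chloride F1. Acylation of this reagent with the Weinreb amide 2-methoxy-N-methoxy-N-methylacetamide gives 1-{6-(benzyloxy)-3-[(1R)-1-(4-benzyloxyphenyl)ethyl]-2,4-bis(methoxymethoxy)phenyl}-2-methoxyethanone F2. Deprotonation with LiN(SiMe3)2 (2.2 equiv, THF, −78 °C) and C-aroylation with 4-methoxybenzoyl chloride follow. This is the direct-aroylation variant of the Baker–Venkataraman sequence. It rejoins the route at 14, which methanolic HCl converts into 16 as in step 6.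

Step 3. The second ortho hydroxyl twists the quinone methide and offers the phosphate a second binding site, so facial discrimination may be poor. Cycloaddition of the quinone methide with unreacted alkene may also compete with hydride transfer. The fallback sets out from 6 and replaces ionic hydride transfer by hydroxyl-directed asymmetric hydrogenation. It uses [Rh(cod)2]BF4 with a screened chiral bisphosphine under H2 pressure in MeOH or CH2Cl2. A phenol oxygen binds rhodium and anchors the alkene, a reaction known for 2-(1-arylvinyl)phenols. The homogeneous catalyst leaves benzyl ethers alone. The fallback rejoins the route at 8 and makes no new compound (F0).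

Step 2. The acetyl group may be enolised by the basic Grignard reagent, and the carbonyl of the doubly charged bis-phenoxide is a poor electrophile, so conversion may stall. The fallback sets out from 2 and masks the phenols before the C–C bond is made, so that a neutral ketone is attacked. MOMCl and iPr2NEt give 1-[4-(benzyloxy)-2,6-bis(methoxymethoxy)phenyl]ethanone F3. Addition of 4 promoted by LaCl3·2LiCl (THF, 0 °C), which suppresses enolisation, gives 1-[4-(benzyloxy)-2,6-bis(methoxymethoxy)phenyl]-1-[4-(benzyloxy)phenyl]ethanol F4. Treatment with p-TsOH in MeOH at 40 °C removes both acetals and dehydrates the alcohol in one operation, rejoining the route at 6.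

Further compounds
F1 | step 6 | {6-(benzyloxy)-3-[(1R)-1-(4-benzyloxyphenyl)ethyl]-2,4-bis(methoxymethoxy)phenyl}magnesium chloride | COCOc1c([Mg]Cl)c(OCc2ccccc2)cc(OCOC)c1[C@H](C)c1ccc(OCc2ccccc2)cc1
F2 | step 6 | 1-{6-(benzyloxy)-3-[(1R)-1-(4-benzyloxyphenyl)ethyl]-2,4-bis(methoxymethoxy)phenyl}-2-methoxyethanone | COCOc1c(C(=O)COC)c(OCc2ccccc2)cc(OCOC)c1[C@H](C)c1ccc(OCc2ccccc2)cc1
F0 | step 3 | none | none
F3 | step 2 | 1-[4-(benzyloxy)-2,6-bis(methoxymethoxy)phenyl]ethanone | CC(=O)c1c(OCOC)cc(OCc2ccccc2)cc1OCOC
F4 | step 2 | 1-[4-(benzyloxy)-2,6-bis(methoxymethoxy)phenyl]-1-[4-(benzyloxy)phenyl]ethanol | CC(O)(c1ccc(OCc2ccccc2)cc1)c1c(OCOC)cc(OCc2ccccc2)cc1OCOC
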